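The benzene ring of the chromene (C4a, C5, C6, C7, C8, C8a) is built from two small pieces instead of substituting a phloroglucinol. The key step exploits that this ring is fully substituted and carries oxygen on C5, C7 and C8a in three different roles. One thermal operation fuses a 3-alkoxycyclobutenone bearing the masked acetyl group with a prenyl-substituted siloxyalkyne into a phenol in which these roles are already set: free OH on C8a (future pyran oxygen O1) between prenyl on C4a and the acetyl precursor on C8, an acid-labile ether on C7, a silyl ether on C5. Pyran closure, unmasking and a methylene bridge to propionylfilicinic acid finish the route.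

Key step: step 5

Remarks on the chemistry:
- The target has no stereocentre. Compounds 10 and 16 are racemic and their centres become sp2 carbons of the arene.
- The C7 oxygen is carried as a tert-butyl ether (from tert-butoxyethyne), not as a primary alkyl ether. A primary ether ortho to the acetyl group could only be removed with a boron or aluminium halide. In an 8-acetylchromene the pyran oxygen O1, a tertiary allylic ether, sits ortho to the same carbonyl and would be ionised by the chelated Lewis acid. The tert-butyl ether falls to protic acid in the same operation as the ketal.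
- Ester 1 is a commercial fragrance chemical. Its acid chloride is made from the dry potassium salt so that no HCl meets the ketal.

Step 1
Reactants: 1 ethyl 2-(2-methyl-1,3-dioxolan-2-yl)acetate
Product: 2 potassium 2-(2-methyl-1,3-dioxolan-2-yl)acetate
Conditions: KOH (1.0 equiv), EtOH–H2O, rt; evaporate, dry under vacuum
Reagents that add atoms: potassium hydroxide [K+].[OH-]
Why: Saponification cannot touch the acid-labile dioxolane, and isolating the dry potassium carboxylate avoids handling the free acid.

Step 2
Reactants: 3 potassium tert-butoxide; 4 trichloroethylene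
Product: 7 tert-butoxyethyne, via dichlorovinyl ether 5 (not isolated), via lithium acetylide 6 (not isolated)
Conditions: THF, −50 °C → rt; n-BuLi (2.2 equiv), −78 → −40 °C; MeOH, −78 °C; distil under reduced pressure below 30 °C, store at −20 °C
Reagents that add atoms: none
Why: This is the established base-mediated alkynyl ether synthesis from trichloroethylene: alkoxide addition to dichloroacetylene formed in solution gives 5, then dehydrochlorination, chlorine–lithium exchange and protonation give the known terminal ynol ether.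

Step 3
Reactants: 2 potassium 2-(2-methyl-1,3-dioxolan-2-yl)acetate; 7 tert-butoxyethyne
Product: 10 rac-3-tert-butoxy-4-(2-methyl-1,3-dioxolan-2-yl)cyclobut-2-en-1-one, via acid chloride 8 (not isolated), via ketene 9 (not isolated)
Conditions: (COCl)2 (1.0 equiv), DMF (cat.), Et2O, 0 °C; then 7 (2 equiv), Et3N (1.3 equiv, slow addition), 0 °C → rt
Reagents that add atoms: none
Why: The salt gives the acid chloride without HCl, Et3N dehydrochlorinates it to aldoketene 9, and the known regioselective ketene–ynol ether [2+2] cycloaddition (ketene carbonyl carbon to the unsubstituted alkyne carbon) gives the 3-alkoxycyclobutenone, whose C4 centre forms racemic and is erased in step 5.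

Step 4
Reactants: 11 ethyl 4-methylpent-3-enoate
Product: 14 triisopropyl[(5-methylhex-4-en-1-yn-1-yl)oxy]silane, via dibromo enolate 12 (not isolated), via lithium ynolate 13 (not isolated)
Conditions: CH2Br2, lithium 2,2,6,6-tetramethylpiperidide, THF, −78 °C; add 11; LiN(SiMe3)2; n-BuLi, −78 °C → rt; i-Pr3SiCl, −78 → 0 °C
Reagents that add atoms: dibromomethane BrCBr; chlorotriisopropylsilane CC(C)[Si](Cl)(C(C)C)C(C)C
Why: Kowalski ester homologation: LiCHBr2 adds to the ester, the dibromo ketone enolate undergoes bromine–lithium exchange and 1,2-shift to the ynolate, and the hindered silyl chloride traps it on oxygen, a known route to silyl ynol ethers.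

Step 5
Reactants: 10 rac-3-tert-butoxy-4-(2-methyl-1,3-dioxolan-2-yl)cyclobut-2-en-1-one; 14 triisopropyl[(5-methylhex-4-en-1-yn-1-yl)oxy]silane
Product: 18 3-tert-butoxy-2-(2-methyl-1,3-dioxolan-2-yl)-6-(3-methylbut-2-en-1-yl)-5-(triisopropylsilyloxy)phenol, via vinylketene 15 (not isolated), via vinylcyclobutenone 16 (not isolated), via dienylketene 17 (not isolated)
Conditions: 14 (1.3 equiv), toluene (0.4 M), degassed, sealed tube, 80 °C then 110 °C
Reagents that add atoms: none
Why: Heating opens cyclobutenone 10 by 4π electrocyclic ring opening (C4 substituent turning outward) to alkoxyvinylketene 15, whose ketene C=C adds to the electron-rich alkyne 14 in a [2+2] cycloaddition that forms C8a–C4a and C5–C6 and gives vinylcyclobutenone 16. A second, reversible 4π opening delivers dienylketene 17, and thermal disrotatory 6π electrocyclisation between the ketene carbon and the diene terminus closes the six-membered carbocycle through the C8a–C8 bond; tautomerisation of the cyclohexadienone gives phenol 18. The closest known reaction is the Danheiser benzannulation of cyclobutenones with siloxyalkynes, extended here to a 3-alkoxycyclobutenone so that the arene comes out 1,3,5-trioxygenated. No stereocentre remains, because the racemic centres of 10 and 16 become sp2 carbons of the arene. The step needs one regiochemical outcome of the [2+2] event, and the polarisation of the siloxyalkyne secures it: its carbon remote from oxygen is the nucleophilic terminus and bonds to the ketene carbonyl carbon, which places prenyl ortho and the silyloxy group meta to the new hydroxyl. Only the isomer of 17 with the vinyl group turned inward can cyclise, but since the opening of 16 is reversible the material should funnel through it.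

Step 6
Reactants: 18 3-tert-butoxy-2-(2-methyl-1,3-dioxolan-2-yl)-6-(3-methylbut-2-en-1-yl)-5-(triisopropylsilyloxy)phenol
Product: 20 7-tert-butoxy-2,2-dimethyl-8-(2-methyl-1,3-dioxolan-2-yl)-5-(triisopropylsilyloxy)-2H-chromene, via o-quinone methide 19 (not isolated)
Conditions: DDQ (1.1 equiv), toluene, rt → 60 °C
Reagents that add atoms: none
Why: DDQ dehydrogenation of an ortho-prenylphenol gives o-quinone methide 19, which closes by oxa-6π electrocyclisation onto the only free hydroxyl (on C8a), so a single 2,2-dimethyl-2H-chromene can form while ketal and ethers stay inert under anhydrous conditions.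

Step 7
Reactants: 20 7-tert-butoxy-2,2-dimethyl-8-(2-methyl-1,3-dioxolan-2-yl)-5-(triisopropylsilyloxy)-2H-chromene
Product: 22 1-[7-hydroxy-2,2-dimethyl-5-(triisopropylsilyloxy)-2H-chromen-8-yl]ethan-1-one, via acetyl tert-butyl ether 21 (not isolated)
Conditions: TFA–CH2Cl2 (1:5), H2O (5 equiv), anisole (5 equiv), 0 °C; aq NaHCO3
Reagents that add atoms: water O
Why: Acidolysis hydrolyses the dioxolane to the acetyl group and cleaves the aryl tert-butyl ether ortho to it by loss of the tert-butyl cation (shed as isobutene, anisole as scavenger so that C6 is not alkylated), while the aryl silyl ether survives brief cold acid and the chromene meets no Lewis acid.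

Step 8
Reactants: 22 1-[7-hydroxy-2,2-dimethyl-5-(triisopropylsilyloxy)-2H-chromen-8-yl]ethan-1-one
Product: 23 1-(5,7-dihydroxy-2,2-dimethyl-2H-chromen-8-yl)ethan-1-one
Conditions: Bu4NF (1.1 equiv), AcOH (1.1 equiv), THF, 0 °C
Reagents that add atoms: none
Why: Fluoride desilylation of an aryl silyl ether, buffered with acetic acid so that the electron-rich phenoxide is not left in basic solution; nothing else in the molecule responds to fluoride.

Step 9
Reactants: 24 flopropione (1-(2,4,6-trihydroxyphenyl)propan-1-one)
Product: 26 3,5-dihydroxy-4,4-dimethyl-2-propanoylcyclohexa-2,5-dien-1-one (propionylfilicinic acid), via monomethyl ketone 25 (not isolated)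
Conditions: NaOMe (3.5 equiv), MeI (2.5 equiv), MeOH, 0 °C → rt; aq HCl
Reagents that add atoms: iodomethane CI
Why: Base-mediated C-methylation of an acylphloroglucinol: two alkylations at the same ring carbon dearomatise the ring to the acylfilicinic acid, the established preparation of this class.

Step 10
Reactants: 26 propionylfilicinic acid
Product: 27 6-[(dimethylamino)methyl]-3,5-dihydroxy-4,4-dimethyl-2-propanoylcyclohexa-2,5-dien-1-one
Conditions: Me2N=CH2 I (Eschenmoser's salt, 1.2 equiv), Et3N (1.0 equiv), CH2Cl2, 0 °C → rt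
Reagents that add atoms: N,N-dimethylmethyleneiminium iodide C=[N+](C)C.[I-]
Why: Mannich aminomethylation at the only enolic C–H of the β-triketone (C6); the preformed iminium salt, used instead of formaldehyde, should suppress methylene-bis dimer formation.

Step 11
Reactants: 23 1-(5,7-dihydroxy-2,2-dimethyl-2H-chromen-8-yl)ethan-1-one; 27 6-[(dimethylamino)methyl]-3,5-dihydroxy-4,4-dimethyl-2-propanoylcyclohexa-2,5-dien-1-one
Product: 29 6-[(8-acetyl-5,7-dihydroxy-2,2-dimethyl-2H-chromen-6-yl)methyl]-3,5-dihydroxy-4,4-dimethyl-2-propanoylcyclohexa-2,5-dien-1-one (target), via methylene trione 28 (not isolated)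
Conditions: 27 (1.2 equiv), 1,4-dioxane, 90 °C, N2 stream
Reagents that add atoms: none
Why: Thermal loss of dimethylamine from the Mannich base (retro-Michael) gives exocyclic enetrione 28, which alkylates the only free aromatic carbon of 23 (C6, between two hydroxyls) in a Michael-type Friedel–Crafts reaction and re-enolises to the methylene-bridged target without forming a stereocentre.

Compound list
1 | ethyl 2-(2-methyl-1,3-dioxolan-2-yl)acetate | CCOC(=O)CC1(C)OCCO1 | starting material
2 | potassium 2-(2-methyl-1,3-dioxolan-2-yl)acetate | CC1(CC(=O)[O-])OCCO1.[K+] | intermediate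
3 | potassium tert-butoxide | CC(C)(C)[O-].[K+] | starting material
4 | trichloroethylene | ClC=C(Cl)Cl | starting material
5 | (E)-1,2-dichlorovinyl tert-butyl ether | CC(C)(C)O/C(Cl)=C\Cl | intermediate (not isolated)
6 | lithium tert-butoxyacetylide | CC(C)(C)OC#C[Li] | intermediate (not isolated)
7 | tert-butoxyethyne | CC(C)(C)OC#C | intermediate
8 | 2-(2-methyl-1,3-dioxolan-2-yl)acetyl chloride | CC1(CC(=O)Cl)OCCO1 | intermediate (not isolated)
9 | 2-(2-methyl-1,3-dioxolan-2-yl)ethen-1-one (ketene) | CC1(C=C=O)OCCO1 | intermediate (not isolated)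
10 | rac-3-tert-butoxy-4-(2-methyl-1,3-dioxolan-2-yl)cyclobut-2-en-1-one | CC(C)(C)OC1=CC(=O)C1C2(C)OCCO2 | intermediate
11 | ethyl 4-methylpent-3-enoate | CCOC(=O)CC=C(C)C | starting material
12 | lithium 1,1-dibromo-5-methylhexa-1,4-dien-2-olate | CC(C)=CCC(O[Li])=C(Br)Br | intermediate (not isolated)
13 | lithium 5-methylhex-4-en-1-yn-1-olate | CC(C)=CCC#CO[Li] | intermediate (not isolated)
14 | triisopropyl[(5-methylhex-4-en-1-yn-1-yl)oxy]silane | CC(C)=CCC#CO[Si](C(C)C)(C(C)C)C(C)C | intermediate
15 | (3Z)-3-tert-butoxy-4-(2-methyl-1,3-dioxolan-2-yl)buta-1,3-dien-1-one | O=C=C/C(OC(C)(C)C)=C/C1(C)OCCO1 | intermediate (not isolated)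
16 | rac-4-[(Z)-1-tert-butoxy-2-(2-methyl-1,3-dioxolan-2-yl)ethenyl]-2-(3-methylbut-2-enyl)-3-(triisopropylsilyloxy)cyclobut-2-en-1-one | O=C1C(CC=C(C)C)=C(O[Si](C(C)C)(C(C)C)C(C)C)C1/C(OC(C)(C)C)=C/C2(C)OCCO2 | intermediate (not isolated)
17 | (3E,5Z)-5-tert-butoxy-6-(2-methyl-1,3-dioxolan-2-yl)-2-(3-methylbut-2-enyl)-3-(triisopropylsilyloxy)hexa-1,3,5-trien-1-one | O=C=C(CC=C(C)C)/C(O[Si](C(C)C)(C(C)C)C(C)C)=C\C(OC(C)(C)C)=C\C1(C)OCCO1 | intermediate (not isolated)
18 | 3-tert-butoxy-2-(2-methyl-1,3-dioxolan-2-yl)-6-(3-methylbut-2-en-1-yl)-5-(triisopropylsilyloxy)phenol | CC(C)(C)Oc1cc(O[Si](C(C)C)(C(C)C)C(C)C)c(CC=C(C)C)c(O)c1C1(C)OCCO1 | intermediate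
19 | (6Z)-3-tert-butoxy-2-(2-methyl-1,3-dioxolan-2-yl)-6-(3-methylbut-2-enylidene)-5-(triisopropylsilyloxy)cyclohexa-2,4-dien-1-one | CC(C)=C/C=C1\C(=O)C(C2(C)OCCO2)=C(OC(C)(C)C)C=C1O[Si](C(C)C)(C(C)C)C(C)C | intermediate (not isolated)
20 | 7-tert-butoxy-2,2-dimethyl-8-(2-methyl-1,3-dioxolan-2-yl)-5-(triisopropylsilyloxy)-2H-chromene | CC(C)(C)Oc1cc(O[Si](C(C)C)(C(C)C)C(C)C)c2C=CC(C)(C)Oc2c1C1(C)OCCO1 | intermediate
21 | 1-[7-tert-butoxy-2,2-dimethyl-5-(triisopropylsilyloxy)-2H-chromen-8-yl]ethan-1-one | CC(=O)c1c(OC(C)(C)C)cc(O[Si](C(C)C)(C(C)C)C(C)C)c2C=CC(C)(C)Oc12 | intermediate (not isolated)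
22 | 1-[7-hydroxy-2,2-dimethyl-5-(triisopropylsilyloxy)-2H-chromen-8-yl]ethan-1-one | CC(=O)c1c(O)cc(O[Si](C(C)C)(C(C)C)C(C)C)c2C=CC(C)(C)Oc12 | intermediate
23 | 1-(5,7-dihydroxy-2,2-dimethyl-2H-chromen-8-yl)ethan-1-one | CC(=O)c1c(O)cc(O)c2C=CC(C)(C)Oc12 | intermediate
24 | flopropione | CCC(=O)c1c(O)cc(O)cc1O | starting material
25 | 1-(2,4,6-trihydroxy-3-methylphenyl)propan-1-one | CCC(=O)c1c(O)cc(O)c(C)c1O | intermediate (not isolated)
26 | 3,5-dihydroxy-4,4-dimethyl-2-propanoylcyclohexa-2,5-dien-1-one (propionylfilicinic acid) | CCC(=O)C1=C(O)C(C)(C)C(O)=CC1=O | intermediate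
27 | 6-[(dimethylamino)methyl]-3,5-dihydroxy-4,4-dimethyl-2-propanoylcyclohexa-2,5-dien-1-one | CCC(=O)C1=C(O)C(C)(C)C(O)=C(CN(C)C)C1=O | intermediate
28 | 3-hydroxy-4,4-dimethyl-6-methylidene-2-propanoylcyclohex-2-ene-1,5-dione | CCC(=O)C1=C(O)C(C)(C)C(=O)C(=C)C1=O | intermediate (not isolated)
29 | 6-[(8-acetyl-5,7-dihydroxy-2,2-dimethyl-2H-chromen-6-yl)methyl]-3,5-dihydroxy-4,4-dimethyl-2-propanoylcyclohexa-2,5-dien-1-one | CCC(=O)C1=C(O)C(C)(C)C(O)=C(Cc2c(O)c3c(c(C(C)=O)c2O)OC(C)(C)C=C3)C1=O | target

Total step count: 11.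
Longest linear sequence: 7 steps (1 → 3 → 5 → 6 → 7 → 8 → 11; the branch through step 2 is equally long).

Steps most likely to fail

Step 5. The vinylogous-ester cyclobutenone may open too slowly, so that at the temperature needed the siloxyalkyne decomposes, the tert-butyl enol ether loses isobutene, or the sequence stalls before the 6π closure. The fallback gives up the de novo arene. It sets out from 27 and comes back at 29. Mannich base 27 is heated in dioxane with commercial 2,4,6-trihydroxyacetophenone to give 6-[(3-acetyl-2,4,6-trihydroxyphenyl)methyl]-3,5-dihydroxy-4,4-dimethyl-2-propanoylcyclohexa-2,5-dien-1-one F1. Heating this with 3-methylbut-2-enal and catalytic ethylenediammonium diacetate in toluene builds the pyran by Knoevenagel condensation and oxa-6π closure at the one free aromatic carbon. This should give 29 together with 6-[(6-acetyl-5,7-dihydroxy-2,2-dimethyl-2H-chromen-8-yl)methyl]-3,5-dihydroxy-4,4-dimethyl-2-propanoylcyclohexa-2,5-dien-1-one F2, the regioisomer closed onto the other hydroxyl, so a chromatographic separation becomes necessary.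

Step 3. The aldoketene may dimerise faster than it is trapped, and tert-butoxyethyne may fragment thermally or under traces of acid before it reacts. The fallback changes the alkyne and the unmasking logic. It sets out from 2 and comes back at 22. Ketene 9, made from 2 through 8 as before, is trapped with commercial, more robust ethoxyacetylene to give rac-3-ethoxy-4-(2-methyl-1,3-dioxolan-2-yl)cyclobut-2-en-1-one F3. Benzannulation with 14 gives 3-ethoxy-2-(2-methyl-1,3-dioxolan-2-yl)-6-(3-methylbut-2-en-1-yl)-5-(triisopropylsilyloxy)phenol F4. DDQ then gives 7-ethoxy-2,2-dimethyl-8-(2-methyl-1,3-dioxolan-2-yl)-5-(triisopropylsilyloxy)-2H-chromene F5. Pyridinium tosylate in wet acetone frees 1-[7-ethoxy-2,2-dimethyl-5-(triisopropylsilyloxy)-2H-chromen-8-yl]ethan-1-one F6. Chelation-controlled de-ethylation ortho to the acetyl group with BCl3 (CH2Cl2, −78 °C, short contact) gives 22. This accepts the Lewis-acid exposure of the pyran that the main route avoids.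

Step 11. Retro-Mannich scrambling may lead to self-condensation of the filicinic unit to its methylene-bis dimer, and capture by the hydrogen-bonded, hindered C6 of 23 may be slow. The fallback reverses the roles of the partners. It sets out from 23 and comes back at 29. Compound 23 is aminomethylated at C6 with Eschenmoser's salt to give 1-[6-[(dimethylamino)methyl]-5,7-dihydroxy-2,2-dimethyl-2H-chromen-8-yl]ethan-1-one F7. Heating F7 in dioxane with an excess of the cheap nucleophile 26 generates the o-quinone methide of the chromene, which 26 traps at its enolic carbon to give 29.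

Further compounds
F1 | step 5 | 6-[(3-acetyl-2,4,6-trihydroxyphenyl)methyl]-3,5-dihydroxy-4,4-dimethyl-2-propanoylcyclohexa-2,5-dien-1-one | CCC(=O)C1=C(O)C(C)(C)C(O)=C(Cc2c(O)cc(O)c(C(C)=O)c2O)C1=O
F2 | step 5 | 6-[(6-acetyl-5,7-dihydroxy-2,2-dimethyl-2H-chromen-8-yl)methyl]-3,5-dihydroxy-4,4-dimethyl-2-propanoylcyclohexa-2,5-dien-1-one | CCC(=O)C1=C(O)C(C)(C)C(O)=C(Cc2c(O)c(C(C)=O)c(O)c3C=CC(C)(C)Oc23)C1=O
F3 | step 3 | rac-3-ethoxy-4-(2-methyl-1,3-dioxolan-2-yl)cyclobut-2-en-1-one | CCOC1=CC(=O)C1C2(C)OCCO2
F4 | step 3 | 3-ethoxy-2-(2-methyl-1,3-dioxolan-2-yl)-6-(3-methylbut-2-en-1-yl)-5-(triisopropylsilyloxy)phenol | CCOc1cc(O[Si](C(C)C)(C(C)C)C(C)C)c(CC=C(C)C)c(O)c1C1(C)OCCO1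
F5 | step 3 | 7-ethoxy-2,2-dimethyl-8-(2-methyl-1,3-dioxolan-2-yl)-5-(triisopropylsilyloxy)-2H-chromene | CCOc1cc(O[Si](C(C)C)(C(C)C)C(C)C)c2C=CC(C)(C)Oc2c1C1(C)OCCO1
F6 | step 3 | 1-[7-ethoxy-2,2-dimethyl-5-(triisopropylsilyloxy)-2H-chromen-8-yl]ethan-1-one | CCOc1cc(O[Si](C(C)C)(C(C)C)C(C)C)c2C=CC(C)(C)Oc2c1C(C)=O
F7 | step 11 | 1-[6-[(dimethylamino)methyl]-5,7-dihydroxy-2,2-dimethyl-2H-chromen-8-yl]ethan-1-one | CC(=O)c1c(O)c(CN(C)C)c(O)c2C=CC(C)(C)Oc12
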